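Ring B comes from (R)-carvone, whose C5 stereocentre controls all others, and ring A is closed last (labdane numbering). The disconnection removes the C2–C3 ethano bridge of ring A: vinylmagnesium bromide supplies both carbons. In one flask it adds to the neopentyl C1 aldehyde on quaternary C10 (C1–C2), the alkoxide is phosphorylated, and the C4 ester enolate closes ring A by SN2′ attack on C3 (C3–C4), setting the C4 quaternary centre stereoconvergently. The step exploits the 1,4-relationship of C1 and C4 across the C5–C10 bond of ring B and the axial C10 methyl, which steers the C4 carboxyl equatorial. The precursor is a ring-B cyclohexene bearing C10(CH3)(CHO), C5–CH(CH3)CO2Bn and the C9 chain.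

Key step: step 12

Remark: labdane numbering is used (ring A = C1–C5 + C10; ring B = C5–C10; C11–C13 = chain on C9; C17 = CH3 on C8; C18 = carboxyl carbon and C19 = CH3 on C4; C20 = CH3 on C10; α = face of H-5, β = face of CH3-20), and the target is read as the (4R,5R,8R,9R,10S) isomer, 8α-acetoxy-14,15,16-trinorlabdane-13,18-dioic acid.

Step 1
Reactants: 1 (R)-(−)-carvone
Product: 2 6-methylcarvone (epimer mixture at the future C10)
Conditions: LiN(iPr)2, THF, −78 °C; MeI, −78 → 0 °C
Reagents that add atoms: iodomethane CI
Why: Kinetic α′-deprotonation gives the cross-conjugated lithium enolate, which is C-methylated at the future C10 (enolate alkylation); the new centre forms as an epimer mixture that is erased in step 2.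

Step 2
Reactants: 2 6-methylcarvone
Product: 3 trimethylsilyl dienol ether
Conditions: LiN(iPr)2, THF, −78 °C; Me3SiCl, −78 °C → rt
Reagents that add atoms: chlorotrimethylsilane C[Si](C)(C)Cl
Why: The only enolate that can form (C9–C10, cross-conjugated) is O-silylated (silyl enol ether formation), which removes the C10 stereocentre and prepares a neutral nucleophile for the next step.

Step 3
Reactants: 3 trimethylsilyl dienol ether
Product: 4 keto acetal with quaternary C10
Conditions: HC(OMe)3, Me3SiOTf (10 mol%), CH2Cl2, −78 °C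
Reagents that add atoms: trimethyl orthoformate COC(OC)OC
Why: A Mukaiyama-type addition of the silyl enol ether to the dimethoxycarbenium ion builds quaternary C10 with C1 at the aldehyde oxidation level; the electrophile should enter trans to the neighbouring C5 isopropenyl group (the usual sense for 6-methylcarvone enolates), so CH3-20 ends cis to it.

Step 4
Reactants: 4 keto acetal; 5 benzyl 3-bromopropyl ether
Product: 7 tertiary allylic alcohol (C9 epimers), via Grignard reagent 6 (not isolated)
Conditions: 5, Mg, THF, rt; anhydrous CeCl3, THF, −78 °C; then 4, −78 → 0 °C; aq NH4Cl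
Reagents that add atoms: none
Why: Organocerium (Grignard/CeCl3) 1,2-addition to the hindered, non-enolisable enone carbonyl installs C11–C13 while suppressing conjugate addition and reduction; the carbinol configuration is irrelevant because C9 becomes sp2 in step 5.

Step 5
Reactants: 7 tertiary allylic alcohol
Product: 8 transposed enone (7-oxo-8-ene)
Conditions: pyridinium chlorochromate (C5H5NH)[CrO3Cl], 4 Å molecular sieves, CH2Cl2, rt
Reagents that add atoms: pyridinium chlorochromate [O-][Cr](=O)(=O)Cl.c1cc[nH+]cc1
Why: Babler–Dauben oxidative 1,3-transposition: the chromate ester of the tertiary allylic alcohol undergoes a [3,3] shift to C7 and is oxidised to the enone, which places the chain on an sp2 C9.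

Step 6
Reactants: 8 transposed enone
Product: 9 7β-allylic alcohol
Conditions: NaBH4, CeCl3·7H2O, MeOH, −78 → 0 °C
Reagents that add atoms: none
Why: Luche 1,2-reduction; axial hydride delivery on the α face, away from the pseudo-axial C10 methyl, should give the 7β-alcohol cis to the C5 isopropenyl group, the same sense as the reduction of carvone to cis-carveol.

Step 7
Reactants: 9 7β-allylic alcohol
Product: 12 7-ene with 9α-H and 9β chain, via sulfonylhydrazine adduct 10 (not isolated), via allylic diazene 11 (not isolated)
Conditions: 2-nitrobenzenesulfonylhydrazide, PPh3, diethyl azodicarboxylate, N-methylmorpholine, −30 °C → rt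
Reagents that add atoms: none
Why: Reductive 1,3-transposition of the allylic alcohol: Mitsunobu displacement with inversion puts nitrogen on the α face of C7, sulfinate is lost, and the retro-ene loss of N2 from the monoalkyl diazene delivers hydrogen suprafacially to the α face of C9 while the alkene returns to C7=C8, so the chain ends β (trans to C1).

Step 8
Reactants: 12 7-ene acetal
Product: 14 C18 primary alcohol (C4 epimers), via alkylborane 13 (not isolated)
Conditions: 9-BBN, THF, 0 °C → rt; then NaOH, H2O2, 0 °C
Reagents that add atoms: hydrogen peroxide OO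
Why: Anti-Markovnikov hydroboration–oxidation in which 9-borabicyclo[3.3.1]nonane takes the 1,1-disubstituted isopropenyl alkene and leaves the hindered trisubstituted ring alkene; the C4 epimer mixture does not matter because C4 is enolised in step 12.

Step 9
Reactants: 14 C18 primary alcohol
Product: 16 C18 carboxylic acid, via aldehyde 15 (not isolated)
Conditions: TEMPO (cat.), NaClO2, NaOCl (cat.), MeCN/phosphate buffer (pH 6.7), 35 °C
Reagents that add atoms: sodium chlorite [Na+].[O-]Cl=O
Why: Oxoammonium/chlorite oxidation of the primary alcohol through the aldehyde to the acid at near-neutral pH, where the dimethyl acetal, the benzyl ether and the ring alkene should survive.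

Step 10
Reactants: 16 C18 carboxylic acid
Product: 17 benzyl ester
Conditions: BnBr, K2CO3, DMF, rt
Reagents that add atoms: benzyl bromide BrCc1ccccc1
Why: Carboxylate O-alkylation (SN2) gives an ester that can be enolised in step 12 and removed at the end by hydrogenolysis without touching the tertiary acetate.

Step 11
Reactants: 17 benzyl ester acetal
Product: 18 aldehyde ester
Conditions: TsOH·H2O (cat.), acetone/H2O, 40 °C
Reagents that add atoms: water O
Why: Acid-catalysed acetal hydrolysis unmasks the non-enolisable neopentyl C1 aldehyde; the benzyl ester, benzyl ether and trisubstituted alkene tolerate mild aqueous acid.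

Step 12
Reactants: 18 aldehyde ester; 19 vinylmagnesium bromide
Product: 23 bicyclic diene ester (ring A closed), via magnesium alkoxide 20 (not isolated), via allylic phosphate 21 (not isolated), via potassium enolate 22 (not isolated)
Conditions: 19 (1.1 equiv), THF, −78 °C; ClP(O)(OEt)2, −78 → −20 °C; KN(SiMe3)2, −78 → 0 °C (one flask); aq NH4Cl
Reagents that add atoms: none
Why: Vinylmagnesium bromide adds to the non-enolisable neopentyl C1 aldehyde (C1–C2 bond), the alkoxide 20 is trapped in the same flask as the allylic phosphate 21, and KN(SiMe3)2 then generates the C4 potassium ester enolate 22, which attacks the vinyl terminus C3 intramolecularly in an SN2′ displacement of phosphate (C3–C4 bond), leaving the C1=C2 alkene. The closest known reaction types are Grignard addition to an aldehyde followed by intramolecular enolate SN2′ allylic alkylation, the metal-free relative of a Tsuji–Trost cyclisation. Ring A closes in the 6-endo-trig (SN2′) mode through a chair-like transition state trans-fused to ring B; attack at C1 would give a cyclobutane and direct SN2 is impossible at the neopentyl C1. C4 is the only stereocentre that survives: the electrophile is delivered from C10, and A(1,3) strain makes H-5 eclipse the enolate C=C, so the C(OK)(OBn) terminus points away from the axial C10 methyl and becomes the equatorial 4α-ester while CH3-19 becomes axial (4β). The step is stereoconvergent, because both C4 epimers of 18, both C1 carbinol epimers and both enolate geometries pass through the same planar C4 and sp2 C1. The selectivities needed are aldehyde-over-ester addition, secured by −78 °C and the α-branched ester, and enolisation at C4 only, secured because C4–H is the only acidic C–H of 21.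

Step 13
Reactants: 23 bicyclic diene ester
Product: 24 8α-tertiary alcohol
Conditions: Mn(dpm)3 [tris(2,2,6,6-tetramethylheptane-3,5-dionato)manganese] (cat.), PhSiH3, O2 (1 atm), iPrOH/CH2Cl2, 0 °C → rt
Reagents that add atoms: dioxygen O=O
Why: Mukaiyama hydration by hydrogen-atom transfer: H adds to C7 to give the tertiary C8 radical (faster than radical formation at the 1,2-disubstituted ring-A alkene), and O2 should be captured on the α face, away from the syn-axial C10 methyl, giving the equatorial 8α-OH and axial CH3-17.

Step 14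
Reactants: 24 8α-tertiary alcohol
Product: 25 8α-acetate
Conditions: AcCl, PhNMe2, CH2Cl2, 0 °C → rt
Reagents that add atoms: acetyl chloride CC(=O)Cl
Why: Acylation of the hindered tertiary alcohol with acetyl chloride and N,N-dimethylaniline; C13 is still a benzyl ether, so no lactone can form, and no stereocentre is touched.

Step 15
Reactants: 25 8α-acetate
Product: 26 acetoxy hydroxy acid
Conditions: H2 (1 atm), 10% Pd/C, EtOAc/EtOH, rt
Reagents that add atoms: none
Why: Heterogeneous hydrogenation and hydrogenolysis over palladium on carbon saturate the C1=C2 alkene and cleave the benzyl ester and benzyl ether, while the tertiary acetate is inert.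

Step 16
Reactants: 26 acetoxy hydroxy acid
Product: 27 target diacid
Conditions: TEMPO (cat.), PhI(OAc)2, MeCN/H2O, rt
Reagents that add atoms: water O
Why: Oxoammonium (TEMPO/PhI(OAc)2) oxidation converts the C13 primary alcohol through the aldehyde hydrate into the carboxylic acid under mildly acidic conditions that should not cleave the tertiary acetate.

Compound list
1 | (R)-(−)-carvone, (5R)-2-methyl-5-(prop-1-en-2-yl)cyclohex-2-en-1-one | CC1=CC[C@@H](C(C)=C)CC1=O | starting material
2 | 6-methylcarvone, 2,6-dimethyl-5-(prop-1-en-2-yl)cyclohex-2-en-1-one with the carvone stereocentre, mixture of epimers at the new methyl-bearing carbon | CC1=CC[C@@H](C(C)=C)C(C)C1=O | intermediate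
3 | trimethyl{[2,6-dimethyl-3-(prop-1-en-2-yl)cyclohexa-1,5-dien-1-yl]oxy}silane, carvone stereocentre retained | CC1=CC[C@@H](C(C)=C)C(C)=C1O[Si](C)(C)C | intermediate
4 | 6-(dimethoxymethyl)-6-methylcarvone: 9-oxo-7-ene ring B; on C10 the CH3 is cis and the CH(OCH3)2 group (C1) trans to the C5 isopropenyl | CC1=CC[C@@H](C(C)=C)[C@](C)(C(OC)OC)C1=O | intermediate
5 | benzyl 3-bromopropyl ether | BrCCCOCc1ccccc1 | starting material
6 | 3-(benzyloxy)propylmagnesium bromide | Br[Mg]CCCOCc1ccccc1 | intermediate
7 | tertiary allylic alcohol: 4 with OH and 3-(benzyloxy)propyl on C9 (C9 epimers), 7-ene | CC1=CC[C@@H](C(C)=C)[C@](C)(C(OC)OC)C1(O)CCCOCc2ccccc2 | intermediate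
8 | transposed enone: 7-oxo-8(9)-ene ring B with 3-(benzyloxy)propyl on C9, C10 CH3/CH(OCH3)2 and C5 isopropenyl as in 4 | CC1=C(CCCOCc2ccccc2)[C@@](C)(C(OC)OC)[C@H](C(C)=C)CC1=O | intermediate
9 | 7β-allylic alcohol of 8 (OH cis to the C5 isopropenyl), 8(9)-ene | CC1=C(CCCOCc2ccccc2)[C@@](C)(C(OC)OC)[C@H](C(C)=C)C[C@@H]1O | intermediate
10 | 7α-[N-(2-nitrobenzenesulfonyl)hydrazin-1-yl] Mitsunobu adduct (C7 inverted), 8(9)-ene | CC1=C(CCCOCc2ccccc2)[C@@](C)(C(OC)OC)[C@H](C(C)=C)C[C@H]1N(N)S(=O)(=O)c3ccccc3[N+](=O)[O-] | intermediate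
11 | 7α-monoalkyl diazene, 8(9)-ene | CC1=C(CCCOCc2ccccc2)[C@@](C)(C(OC)OC)[C@H](C(C)=C)C[C@H]1N=N | intermediate
12 | ring-B 7-ene: C5 isopropenyl (β), C10 CH3 (β) and CH(OCH3)2 (α), C9 H (α) and 3-(benzyloxy)propyl (β), C8 methyl | CC1=CC[C@@H](C(C)=C)[C@](C)(C(OC)OC)[C@H]1CCCOCc2ccccc2 | intermediate
13 | B-alkyl-9-borabicyclo[3.3.1]nonane: 12 with boron on C18 (C4 epimers) | CC1=CC[C@@H](C(C)CB2C3CCCC2CCC3)[C@](C)(C(OC)OC)[C@H]1CCCOCc4ccccc4 | intermediate
14 | C18 primary alcohol: C5 carries CH(CH3)CH2OH (C4 epimers), rest as 12 | CC1=CC[C@@H](C(C)CO)[C@](C)(C(OC)OC)[C@H]1CCCOCc2ccccc2 | intermediate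
15 | C18 aldehyde: C5 carries CH(CH3)CHO (C4 epimers) | CC1=CC[C@@H](C(C)C=O)[C@](C)(C(OC)OC)[C@H]1CCCOCc2ccccc2 | intermediate
16 | C18 carboxylic acid: C5 carries CH(CH3)CO2H (C4 epimers) | CC1=CC[C@@H](C(C)C(=O)O)[C@](C)(C(OC)OC)[C@H]1CCCOCc2ccccc2 | intermediate
17 | benzyl ester of 16 (C4 epimers), C1 still the dimethyl acetal | CC1=CC[C@@H](C(C)C(=O)OCc2ccccc2)[C@](C)(C(OC)OC)[C@H]1CCCOCc3ccccc3 | intermediate
18 | aldehyde ester: ring-B 7-ene with C10(CH3)(CHO), C5–CH(CH3)CO2Bn (C4 epimers) and 9β-(3-benzyloxypropyl) | CC1=CC[C@@H](C(C)C(=O)OCc2ccccc2)[C@](C)(C=O)[C@H]1CCCOCc3ccccc3 | intermediate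
19 | vinylmagnesium bromide | C=C[Mg]Br | starting material
20 | bromomagnesium alkoxide of the C1 vinyl carbinol (C1 and C4 epimers) | CC1=CC[C@@H](C(C)C(=O)OCc2ccccc2)[C@](C)(C(O[Mg]Br)C=C)[C@H]1CCCOCc3ccccc3 | intermediate
21 | C1 allylic diethyl phosphate (C1 and C4 epimers) | CC1=CC[C@@H](C(C)C(=O)OCc2ccccc2)[C@](C)(C(OP(=O)(OCC)OCC)C=C)[C@H]1CCCOCc3ccccc3 | intermediate
22 | potassium ester enolate of 21 at C4 | CC1=CC[C@@H](C(C)=C(O[K])OCc2ccccc2)[C@](C)(C(OP(=O)(OCC)OCC)C=C)[C@H]1CCCOCc3ccccc3 | intermediate
23 | benzyl 13-(benzyloxy)-14,15,16-trinorlabda-1,7-dien-18-oate (trans-fused; 4α-CO2Bn, 4β-CH3, 5α-H, 9β chain, 10β-CH3) | CC1=CC[C@@H]2[C@](C)(C=CC[C@@]2(C)C(=O)OCc3ccccc3)[C@H]1CCCOCc4ccccc4 | intermediate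
24 | benzyl 13-(benzyloxy)-8α-hydroxy-14,15,16-trinorlabd-1-en-18-oate | O[C@]1(C)CC[C@@H]2[C@](C)(C=CC[C@@]2(C)C(=O)OCc3ccccc3)[C@H]1CCCOCc4ccccc4 | intermediate
25 | benzyl 8α-acetoxy-13-(benzyloxy)-14,15,16-trinorlabd-1-en-18-oate | CC(=O)O[C@]1(C)CC[C@@H]2[C@](C)(C=CC[C@@]2(C)C(=O)OCc3ccccc3)[C@H]1CCCOCc4ccccc4 | intermediate
26 | 8α-acetoxy-13-hydroxy-14,15,16-trinorlabdan-18-oic acid | CC(=O)O[C@]1(C)CC[C@@H]2[C@](C)(CCC[C@@]2(C)C(=O)O)[C@H]1CCCO | intermediate
27 | 8α-acetoxy-14,15,16-trinorlabdane-13,18-dioic acid, 3-[(1R,2R,4aR,5R,8aS)-2-acetoxy-5-carboxy-2,5,8a-trimethyldecahydronaphthalen-1-yl]propanoic acid | CC(=O)O[C@]1(C)CC[C@@H]2[C@](C)(CCC[C@@]2(C)C(=O)O)[C@H]1CCC(=O)O | target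

Total step count: 16. Longest linear sequence: 16 steps, from (R)-carvone (1) to 27.

Steps most likely to fail

1. Step 12 (key step). What may go wrong: translactonisation of the magnesium alkoxide onto the benzyl ester before it is phosphorylated; a 1,3-shift of the phosphate to the primary (E)-allylic position, which cannot close a six-membered ring; or slow C–C bond formation at the fully substituted enolate carbon. Fallback (stepwise, through a π-allyl palladium complex instead of direct SN2′): starting from 18, addition of 19 at −78 °C and aqueous quench should give the C1 vinyl carbinol F1. ClCO2Me/pyridine converts it into the allylic methyl carbonate F2. Deprotonation with LiN(SiMe3)2, transmetalation with ZnCl2 and catalysis by zerovalent palladium (Pd(PPh3)4, THF, 0 °C → rt) ionise the carbonate, and the tethered zinc ester enolate attacks the π-allyl terminus C3 (Tsuji–Trost allylic alkylation). This returns to 23 with the same sense of induction at C4.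

2. Step 13. What may go wrong: competing hydrogen-atom transfer to the ring-A alkene, or erosion of facial selectivity in oxygen capture at C8. Fallback (osmylation and deoxygenation instead of radical hydration): starting from 23, RhCl(PPh3)3/H2 should saturate only the disubstituted C1=C2 alkene to give the 7-ene F3. OsO4 (cat.)/N-methylmorpholine N-oxide adds from the α face to give the 7α,8α-diol F4. PhOC(S)Cl/pyridine acylates only the secondary 7-hydroxyl to give the thionocarbonate F5. Bu3SnH/AIBN (Barton–McCombie deoxygenation) removes it to give the 8α-alcohol F6. AcCl/PhNMe2 gives the acetate F7, and H2 over 10% Pd/C cleaves both benzyl groups to rejoin the route at 26.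

3. Step 7. What may go wrong: incomplete Mitsunobu displacement at the hindered allylic carbinol, or SN2′ capture of the nucleophile, either of which would erode the configuration at C9. Fallback (hydride delivery from palladium instead of a diazene retro-ene): starting from 9, formylation (HCO2H, DCC, DMAP) gives the allylic formate F8. Pd(OAc)2/PBu3 in refluxing dioxane ionises it with inversion, the π-allyl palladium formate loses CO2, and the hydride is delivered from palladium (α face) to the more substituted terminus C9, giving 12.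

Further compounds
F1 | step 12 | C1 vinyl carbinol of 18 (C1 and C4 epimers) | CC1=CC[C@@H](C(C)C(=O)OCc2ccccc2)[C@](C)(C(O)C=C)[C@H]1CCCOCc3ccccc3
F2 | step 12 | allylic methyl carbonate of F1 | CC1=CC[C@@H](C(C)C(=O)OCc2ccccc2)[C@](C)(C(OC(=O)OC)C=C)[C@H]1CCCOCc3ccccc3
F3 | step 13 | benzyl 13-(benzyloxy)-14,15,16-trinorlabd-7-en-18-oate | CC1=CC[C@@H]2[C@](C)(CCC[C@@]2(C)C(=O)OCc3ccccc3)[C@H]1CCCOCc4ccccc4
F4 | step 13 | benzyl 13-(benzyloxy)-7α,8α-dihydroxy-14,15,16-trinorlabdan-18-oate | O[C@]1(C)[C@H](O)C[C@@H]2[C@](C)(CCC[C@@]2(C)C(=O)OCc3ccccc3)[C@H]1CCCOCc4ccccc4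
F5 | step 13 | 7α-O-(phenoxythiocarbonyl) derivative of F4 | O[C@]1(C)[C@H](OC(=S)Oc3ccccc3)C[C@@H]2[C@](C)(CCC[C@@]2(C)C(=O)OCc4ccccc4)[C@H]1CCCOCc5ccccc5
F6 | step 13 | benzyl 13-(benzyloxy)-8α-hydroxy-14,15,16-trinorlabdan-18-oate | O[C@]1(C)CC[C@@H]2[C@](C)(CCC[C@@]2(C)C(=O)OCc3ccccc3)[C@H]1CCCOCc4ccccc4
F7 | step 13 | benzyl 8α-acetoxy-13-(benzyloxy)-14,15,16-trinorlabdan-18-oate | CC(=O)O[C@]1(C)CC[C@@H]2[C@](C)(CCC[C@@]2(C)C(=O)OCc3ccccc3)[C@H]1CCCOCc4ccccc4
F8 | step 7 | 7β-formate of 9 | CC1=C(CCCOCc2ccccc2)[C@@](C)(C(OC)OC)[C@H](C(C)=C)C[C@@H]1OC=O
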